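**Late level.** Late in the run the right-handed substrate should lie on a flat level, so I find that level first and then draw the curve up to it.

| flask | left-handed substrate | right-handed substrate | solid reagent | free catalyst | remark | time |
|---|---|---|---|---|---|---|
| theta | 0.0090 M | 0.0090 M | 0.0216 M | 18 µM | run made earlier |  |
| epsilon | 0.036 M | 0.036 M | 0.0216 M | 18 µM | run made earlier |  |
| flask | 0.018 M | 0.018 M | 0.0216 M | 18 µM |  | 2.0 h |

| run | time / min | right-handed substrate / % | left-handed substrate / % |
|---|---|---|---|
| theta | 30.0 | 36.9 | 0 |
| theta | 60.0 | 27.7 | 0 |
| theta | 90.0 | 22.3 | 0 |
| theta | 120 | 19.3 | 0 |
| epsilon | 15.0 | 49.9 | 27.5 |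
| epsilon | 40.0 | 49.4 | 20.8 |
| epsilon | 80.0 | 49.1 | 20.5 |
| epsilon | 120 | 49.5 | 21.1 |

(each reading ± 0.3 percentage points)

- free catalyst is single-handed; left-handed substrate and right-handed substrate are mirror images of each other, charged as a racemate, each of them at the stated concentration
- solid, in amounts per volume of the solution: solid reagent
- steps thought possible: free catalyst + left-handed substrate <-> catalyst intermediate A; free catalyst + right-handed substrate <-> catalyst intermediate B; partner + catalyst intermediate A -> free catalyst + left-handed product; partner + catalyst intermediate B -> free catalyst + right-handed product; left-handed product <-> right-handed product; free catalyst -> spent catalyst; solid reagent <-> partner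
- at the start none of the solid reagent is in solution

1. whether the excess of right-handed substrate over left-handed substrate among what is left of the two reaches 80% by 2.0 h (no / yes)
2. the highest excess of right-handed substrate over left-handed substrate among what is left of the two up to 2.0 h

**Reagent ceiling.** The epsilon run stands still, with 29.4% of both substrates reacted at 120 min. That reading lies close to the solid charge over both substrate charges, 30.0%, so one solid reagent serves one substrate. For the flask that ratio is 60.0%: the reagent ceiling, the share of both substrates together that the solid reagent can turn at one to one. Against both substrates together the solid reagent is the limiting reagent, since the flask holds less of it than of the two. If the left-handed substrate goes first in the flask, I expect the right-handed substrate to level at 40.0% of both.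

**The curve.** In the epsilon run the left-handed substrate falls 29 percentage points, far more than the right-handed substrate's 0.5 points, so I expect the right-handed curve in the flask to start flat. The first epsilon reading gives an average pace of 0.00108 M min⁻¹, which I borrow for the flask as an estimate. At that pace the left-handed charge of the flask lasts until a knee near 16.7 min. With the right-handed substrate held at its charge, the excess in the flask reaches 80% when the left-handed substrate is 0.111 of the right-handed, by this estimate near 14.8 min. After the knee I expect the right-handed substrate in the flask to take the spare 0.00360 M and bend down to its level, while the excess runs towards 100%.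

**The forecast.** It says yes, with a top of 99.7%. With L for the left-handed substrate, it reasons: “The flask has 1.2 equivalents of reagent relative to L, leaving about 0.0036 M spare after L is consumed”.

**The result.** The flask answers yes, with a top excess of >99.9%, and passes 80% at 17.6 min, with right-handed substrate at 48.0% of both charged.

    free catalyst + left-handed substrate ⇌ catalyst intermediate A (K = 640 M⁻¹, k = 34000 M⁻¹ s⁻¹)
    free catalyst + right-handed substrate ⇌ catalyst intermediate B (K = 30.0 M⁻¹, k = 5800 M⁻¹ s⁻¹)
    partner + catalyst intermediate A → free catalyst + left-handed product (k = 1100 M⁻¹ s⁻¹)
    partner + catalyst intermediate B → free catalyst + right-handed product (k = 420 M⁻¹ s⁻¹)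
    left-handed product ⇌ right-handed product (k = 0.0150 s⁻¹)
    free catalyst → spent catalyst (k = 2.80 × 10⁻⁴ s⁻¹)
    solid reagent ⇌ partner, rate k7*(cs7 - [partner]) while solid is left; crystals form when [partner] > cs7 (solubility = 1.50 mM, k = 0.0380 s⁻¹)

By 2.00 h, 60.0% of both substrates in the flask has reacted, against the ceiling of 60.0%, with the solid reagent at 0% of its charge. In the theta run the ceiling reckons to 120%, above the whole charge, yet the reading at 120 min shows 80.7% reacted.

(All runs are calculated for an exercise, noise included.)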